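**Retrosynthetic overview**

- The target is released from a fully silylated ester. The ester is made from the C2a alcohol and O-silyl p-coumaric acid, and the C2a alcohol from a C2 aldehyde, so C2a (aldehyde) and C3a (silyl ether) are differentiated from the moment ring B exists.
- The strategy rests on two features: C1 is benzylic to the pendant ring and para to its free hydroxyl (the terminus of a para-quinone methide), and C2 is alpha to C2a (as an aldehyde, an enamine carbon). The C1–C2 bond is therefore the disconnection.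
- Ring B is the only ring formed. It closes by intramolecular 1,6-addition of the enamine to the quinone methide, with C3 as the only stored stereocentre; ring A and the pendant ring are bought as 6-bromovanillin and vanillin.
- The open-chain precursor comes from a ring A aryl bromide: bromine–lithium exchange and addition to O-silyl vanillin (C8a–C1 bond), alkene cleavage to the C2a aldehyde, then release of the pendant phenol only.
- C3 is set by alkylating the pent-4-enoyl imide of (R)-4-benzyloxazolidin-2-one with the ring A benzylic bromide.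

Key step: step 12

Assumption: tetralin numbering is used (C1 bears the pendant aryl group, C2 the carbon C2a, C3 the carbon C3a, C4 is the ring CH2), and the carbinol carbon of the benzhydrol intermediates 16–19 is carried as a mixture of both epimers, because both give the same planar quinone methide.

**Route**

Step 1
Reactants: 1 6-bromovanillin (2-bromo-4-hydroxy-5-methoxybenzaldehyde)
Product: 2 2-bromo-5-methoxy-4-(triisopropylsilyloxy)benzaldehyde
Conditions: i-Pr3SiCl, imidazole, DMF, rt
Reagents that add atoms: triisopropylsilyl chloride, CC(C)[Si](Cl)(C(C)C)C(C)C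
Why: Imidazole-promoted silyl ether formation on the acidic phenol masks the para-hydroxyl, so that the later benzylic bromide cannot collapse to a quinone methide and the ring A oxygen stays blocked through the key step.

Step 2
Reactants: 2 2-bromo-5-methoxy-4-(triisopropylsilyloxy)benzaldehyde
Product: 3 [2-bromo-5-methoxy-4-(triisopropylsilyloxy)phenyl]methanol
Conditions: NaBH4, THF/MeOH, 0 °C
Reagents that add atoms: none
Why: Borohydride reduction of the aryl aldehyde is fast at 0 °C and leaves the aryl bromide and the hindered aryl silyl ether untouched.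

Step 3
Reactants: 3 [2-bromo-5-methoxy-4-(triisopropylsilyloxy)phenyl]methanol
Product: 4 1-bromo-2-(bromomethyl)-4-methoxy-5-(triisopropylsilyloxy)benzene
Conditions: CBr4, PPh3, CH2Cl2, 0 °C
Reagents that add atoms: carbon tetrabromide, BrC(Br)(Br)Br
Why: The Appel reaction converts the benzylic alcohol into the bromide under neutral conditions that the silyl ether tolerates; the bromide should be used without storage.

Step 4
Reactants: 5 pent-4-enoic acid; 6 (R)-4-benzyloxazolidin-2-one
Product: 8 (R)-4-benzyl-3-(pent-4-enoyl)oxazolidin-2-one, via pent-4-enoic pivalic anhydride 7 (not isolated)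
Conditions: t-BuCOCl, Et3N, THF, −20 °C; then 6, LiCl, −20 °C → rt
Reagents that add atoms: none
Why: N-acylation of the oxazolidinone through the mixed pivalic anhydride (LiCl/Et3N protocol) should go at the unhindered pentenoyl carbonyl.

Step 5
Reactants: 8 (R)-4-benzyl-3-(pent-4-enoyl)oxazolidin-2-one; 4 1-bromo-2-(bromomethyl)-4-methoxy-5-(triisopropylsilyloxy)benzene
Product: 10 (R)-4-benzyl-3-[(2S)-2-{[2-bromo-5-methoxy-4-(triisopropylsilyloxy)phenyl]methyl}pent-4-enoyl]oxazolidin-2-one, via sodium Z-enolate 9 (not isolated)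
Conditions: NaN(SiMe3)2, THF, −78 °C; then 4, −78 → −30 °C
Reagents that add atoms: none
Why: In this Evans asymmetric alkylation the chelated Z-enolate is attacked by the reactive benzylic bromide on the face opposite the 4-benzyl group of the (R)-auxiliary, which sets the new centre as (S); it becomes C3 of the tetralin, where the descriptor reads (R) only because the neighbouring groups change priority.

Step 6
Reactants: 10 the alkylated imide
Product: 11 (2S)-2-{[2-bromo-5-methoxy-4-(triisopropylsilyloxy)phenyl]methyl}pent-4-en-1-ol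
Conditions: LiBH4, MeOH (1 equiv), Et2O/THF, 0 °C
Reagents that add atoms: none
Why: Reductive cleavage of the N-acyl oxazolidinone with LiBH4 should give the primary alcohol (the future C3a) without touching the stereocentre, the aryl bromide or the alkene, and returns the auxiliary.

Step 7
Reactants: 11 (2S)-2-{[2-bromo-5-methoxy-4-(triisopropylsilyloxy)phenyl]methyl}pent-4-en-1-ol
Product: 12 tert-butyl{[(2S)-2-{[2-bromo-5-methoxy-4-(triisopropylsilyloxy)phenyl]methyl}pent-4-en-1-yl]oxy}dimethylsilane
Conditions: t-BuMe2SiCl, imidazole, CH2Cl2, rt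
Reagents that add atoms: tert-butyldimethylsilyl chloride, CC(C)(C)[Si](C)(C)Cl
Why: Standard silylation of the primary alcohol gives an alkyl silyl ether that survives organolithium, periodate and carbonate conditions.

Step 8
Reactants: 13 vanillin
Product: 14 4-(tert-butyldimethylsilyloxy)-3-methoxybenzaldehyde
Conditions: t-BuMe2SiCl, imidazole, CH2Cl2, rt
Reagents that add atoms: tert-butyldimethylsilyl chloride, CC(C)(C)[Si](C)(C)Cl
Why: Silyl ether formation on the phenol; the less hindered silyl group is chosen here so that this aryl ether can later be cleaved in the presence of the ring A triisopropylsilyl ether.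

Step 9
Reactants: 12 the aryl bromide; 14 4-(tert-butyldimethylsilyloxy)-3-methoxybenzaldehyde
Product: 16 {2-[(2S)-2-{[(tert-butyldimethylsilyl)oxy]methyl}pent-4-en-1-yl]-4-methoxy-5-(triisopropylsilyloxy)phenyl}[4-(tert-butyldimethylsilyloxy)-3-methoxyphenyl]methanol (both carbinol epimers), via aryllithium 15 (not isolated)
Conditions: t-BuLi (2 equiv), Et2O, −78 °C; then 14, −78 °C; aq NH4Cl at −78 °C
Reagents that add atoms: none
Why: Bromine–lithium exchange followed by 1,2-addition of the aryllithium to the aldehyde forms the C8a–C1 bond; at −78 °C the alkene and the silyl ethers are inert, and the cold quench prevents silyl transfer to the new alkoxide.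

Step 10
Reactants: 16 the benzhydrol with terminal alkene
Product: 18 (3R)-3-{[(tert-butyldimethylsilyl)oxy]methyl}-4-{2-[[4-(tert-butyldimethylsilyloxy)-3-methoxyphenyl](hydroxy)methyl]-5-methoxy-4-(triisopropylsilyloxy)phenyl}butanal, via vicinal diol 17 (not isolated)
Conditions: OsO4 (2 mol%), NaIO4, 2,6-lutidine, dioxane/H2O (3:1), rt
Reagents that add atoms: osmium tetroxide (catalytic oxygen carrier), O=[Os](=O)(=O)=O; sodium periodate (terminal oxidant), [Na+].[O-]I(=O)(=O)=O
Why: Lemieux–Johnson oxidative cleavage (dihydroxylation, then periodate glycol cleavage) turns the terminal alkene into the C2a aldehyde; it is run while both phenols are still silylated, because periodate would oxidise a free guaiacol.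

Step 11
Reactants: 18 the aldehyde with silylated pendant phenol
Product: 19 (3R)-3-{[(tert-butyldimethylsilyl)oxy]methyl}-4-{2-[hydroxy(4-hydroxy-3-methoxyphenyl)methyl]-5-methoxy-4-(triisopropylsilyloxy)phenyl}butanal
Conditions: K2CO3, MeOH/THF, 0 °C → rt, stopped when 18 is consumed; pH 7 buffer
Reagents that add atoms: none
Why: Base-mediated methanolysis of an aryl silyl ether: aryl tert-butyldimethylsilyl ethers are solvolysed by alkaline methanol far faster than the more hindered aryl triisopropylsilyl ether, the alkyl silyl ether is inert to carbonate, and the aldehyde has no alpha stereocentre to lose.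

Step 12
Reactants: 19 the aldehyde 4-hydroxybenzhydrol
Product: 21 (1S,2R,3R)-3-{[(tert-butyldimethylsilyl)oxy]methyl}-1-(4-hydroxy-3-methoxyphenyl)-6-methoxy-7-(triisopropylsilyloxy)-1,2,3,4-tetrahydronaphthalene-2-carbaldehyde, via enamine quinone methide 20 (not isolated)
Conditions: (R)-α,α-diphenylprolinol trimethylsilyl ether (20 mol%), (PhO)2P(O)OH (20 mol%), CHCl3 (0.02 M), 30 °C
Reagents that add atoms: none
Why: The secondary amine condenses with the C2a aldehyde to the E-enamine while the acid co-catalyst dehydrates the 4-hydroxybenzhydrol (either epimer) to the para-quinone methide whose exocyclic carbon is C1; the enamine carbon C2 then adds to C1 in a 1,6-conjugate addition driven by rearomatisation of the pendant phenol, and hydrolysis of the iminium ion returns the catalyst. The closest known reaction type is the secondary-amine-catalysed 1,6-addition of aldehydes to para-quinone methides generated in situ from 4-hydroxybenzyl alcohols, applied here within one molecule. Ring B closes in a 6-(enolexo)-exo-trig mode, since both the enamine double bond and the quinone methide double bond are exocyclic to the new ring. C1 is set by a chair-like transition state in which the C3 silyloxymethyl group and the quinonoid aryl group are both equatorial (1,3-cis); C2 is set trans to both by attack on the enamine face that the (R)-configured catalyst leaves open, and it can in any case equilibrate to the equatorial aldehyde through the enamine. The step needs facial selectivity at C1 and C2 relative to C3 and site selectivity for the pendant ring: only that ring has a free hydroxyl para to the carbinol carbon, the ring A oxygen at C7 is silylated and meta to C1, and high dilution favours ring closure over intermolecular addition.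

Step 13
Reactants: 21 the tetralin aldehyde with free pendant phenol
Product: 22 (1S,2R,3R)-3-{[(tert-butyldimethylsilyl)oxy]methyl}-1-[4-(tert-butyldimethylsilyloxy)-3-methoxyphenyl]-6-methoxy-7-(triisopropylsilyloxy)-1,2,3,4-tetrahydronaphthalene-2-carbaldehyde
Conditions: t-BuMe2SiCl, imidazole, CH2Cl2, 0 °C → rt
Reagents that add atoms: tert-butyldimethylsilyl chloride, CC(C)(C)[Si](C)(C)Cl
Why: Silyl ether formation on the only free hydroxyl; the aldehyde is inert, and C2 already has the thermodynamically preferred equatorial configuration, so imidazole cannot erode it.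

Step 14
Reactants: 22 the fully silylated tetralin aldehyde
Product: 23 [(1S,2R,3R)-3-{[(tert-butyldimethylsilyl)oxy]methyl}-1-[4-(tert-butyldimethylsilyloxy)-3-methoxyphenyl]-6-methoxy-7-(triisopropylsilyloxy)-1,2,3,4-tetrahydronaphthalen-2-yl]methanol
Conditions: NaBH4, THF/EtOH, −20 → 0 °C
Reagents that add atoms: none
Why: Borohydride reduction of the aldehyde gives the C2a primary alcohol as the only free hydroxyl; the short, cold reaction spares the aryl silyl ethers and creates no new stereocentre.

Step 15
Reactants: 24 p-coumaric acid ((E)-3-(4-hydroxyphenyl)prop-2-enoic acid)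
Product: 26 (E)-3-[4-(tert-butyldimethylsilyloxy)phenyl]prop-2-enoic acid, via bis-silylated coumarate 25 (not isolated)
Conditions: t-BuMe2SiCl (2.2 equiv), imidazole, DMF, rt; then AcOH/THF/H2O, rt
Reagents that add atoms: tert-butyldimethylsilyl chloride, CC(C)(C)[Si](C)(C)Cl
Why: Silylation of both acidic hydroxyls followed by selective hydrolysis of the very labile silyl ester under mild aqueous acid, which leaves the aryl silyl ether intact.

Step 16
Reactants: 23 the C2a alcohol; 26 (E)-3-[4-(tert-butyldimethylsilyloxy)phenyl]prop-2-enoic acid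
Product: 27 [(1S,2R,3R)-3-{[(tert-butyldimethylsilyl)oxy]methyl}-1-[4-(tert-butyldimethylsilyloxy)-3-methoxyphenyl]-6-methoxy-7-(triisopropylsilyloxy)-1,2,3,4-tetrahydronaphthalen-2-yl]methyl (E)-3-[4-(tert-butyldimethylsilyloxy)phenyl]prop-2-enoate
Conditions: EDC·HCl (1-ethyl-3-(3-dimethylaminopropyl)carbodiimide hydrochloride), 4-(dimethylamino)pyridine, CH2Cl2, 0 °C → rt
Reagents that add atoms: none
Why: Steglich-type carbodiimide esterification acylates the single free primary hydroxyl; every phenol and the C3a oxygen are silylated, so no site selectivity is required.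

Step 17
Reactants: 27 the fully silylated ester
Product: 28 [(1S,2R,3R)-7-hydroxy-1-(4-hydroxy-3-methoxyphenyl)-3-(hydroxymethyl)-6-methoxy-1,2,3,4-tetrahydronaphthalen-2-yl]methyl (E)-3-(4-hydroxyphenyl)prop-2-enoate (CNP0403384.1)
Conditions: Bu4NF, AcOH (1:1, excess), THF, 0 °C → rt
Reagents that add atoms: none
Why: Fluoride-induced cleavage of the three aryl silyl ethers and the primary alkyl silyl ether; the acetic acid buffer is meant to protect the cinnamate ester from cleavage and from migration to the freed C3a hydroxyl.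

**Compound list**

1 | 6-bromovanillin (2-bromo-4-hydroxy-5-methoxybenzaldehyde) | COc1cc(C=O)c(Br)cc1O | starting material
2 | 2-bromo-5-methoxy-4-(triisopropylsilyloxy)benzaldehyde | COc1cc(C=O)c(Br)cc1O[Si](C(C)C)(C(C)C)C(C)C | intermediate
3 | [2-bromo-5-methoxy-4-(triisopropylsilyloxy)phenyl]methanol | COc1cc(CO)c(Br)cc1O[Si](C(C)C)(C(C)C)C(C)C | intermediate
4 | 1-bromo-2-(bromomethyl)-4-methoxy-5-(triisopropylsilyloxy)benzene | COc1cc(CBr)c(Br)cc1O[Si](C(C)C)(C(C)C)C(C)C | intermediate
5 | pent-4-enoic acid | C=CCCC(=O)O | starting material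
6 | (R)-4-benzyloxazolidin-2-one | O=C1N[C@H](Cc2ccccc2)CO1 | starting material
7 | pent-4-enoic pivalic anhydride (formed in the flask) | C=CCCC(=O)OC(=O)C(C)(C)C | intermediate
8 | (R)-4-benzyl-3-(pent-4-enoyl)oxazolidin-2-one | C=CCCC(=O)N1[C@H](Cc2ccccc2)COC1=O | intermediate
9 | sodium Z-enolate of imide 8 (formed in the flask) | C=CC/C=C(\[O-])N1[C@H](Cc2ccccc2)COC1=O.[Na+] | intermediate
10 | (R)-4-benzyl-3-[(2S)-2-{[2-bromo-5-methoxy-4-(triisopropylsilyloxy)phenyl]methyl}pent-4-enoyl]oxazolidin-2-one | C=CC[C@@H](Cc1cc(OC)c(O[Si](C(C)C)(C(C)C)C(C)C)cc1Br)C(=O)N1[C@H](Cc2ccccc2)COC1=O | intermediate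
11 | (2S)-2-{[2-bromo-5-methoxy-4-(triisopropylsilyloxy)phenyl]methyl}pent-4-en-1-ol | C=CC[C@@H](Cc1cc(OC)c(O[Si](C(C)C)(C(C)C)C(C)C)cc1Br)CO | intermediate
12 | tert-butyl{[(2S)-2-{[2-bromo-5-methoxy-4-(triisopropylsilyloxy)phenyl]methyl}pent-4-en-1-yl]oxy}dimethylsilane | C=CC[C@@H](Cc1cc(OC)c(O[Si](C(C)C)(C(C)C)C(C)C)cc1Br)CO[Si](C)(C)C(C)(C)C | intermediate
13 | vanillin | COc1cc(C=O)ccc1O | starting material
14 | 4-(tert-butyldimethylsilyloxy)-3-methoxybenzaldehyde | COc1cc(C=O)ccc1O[Si](C)(C)C(C)(C)C | intermediate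
15 | aryllithium from 12, lithium in place of bromine (formed in the flask) | C=CC[C@@H](Cc1cc(OC)c(O[Si](C(C)C)(C(C)C)C(C)C)cc1[Li])CO[Si](C)(C)C(C)(C)C | intermediate
16 | {2-[(2S)-2-{[(tert-butyldimethylsilyl)oxy]methyl}pent-4-en-1-yl]-4-methoxy-5-(triisopropylsilyloxy)phenyl}[4-(tert-butyldimethylsilyloxy)-3-methoxyphenyl]methanol, both carbinol epimers | C=CC[C@@H](Cc1cc(OC)c(O[Si](C(C)C)(C(C)C)C(C)C)cc1C(O)c1ccc(O[Si](C)(C)C(C)(C)C)c(OC)c1)CO[Si](C)(C)C(C)(C)C | intermediate
17 | (4R)-4-{[(tert-butyldimethylsilyl)oxy]methyl}-5-{2-[[4-(tert-butyldimethylsilyloxy)-3-methoxyphenyl](hydroxy)methyl]-5-methoxy-4-(triisopropylsilyloxy)phenyl}pentane-1,2-diol (formed in the flask) | COc1cc(C[C@@H](CO[Si](C)(C)C(C)(C)C)CC(O)CO)c(cc1O[Si](C(C)C)(C(C)C)C(C)C)C(O)c1ccc(O[Si](C)(C)C(C)(C)C)c(OC)c1 | intermediate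
18 | (3R)-3-{[(tert-butyldimethylsilyl)oxy]methyl}-4-{2-[[4-(tert-butyldimethylsilyloxy)-3-methoxyphenyl](hydroxy)methyl]-5-methoxy-4-(triisopropylsilyloxy)phenyl}butanal | COc1cc(C[C@@H](CO[Si](C)(C)C(C)(C)C)CC=O)c(cc1O[Si](C(C)C)(C(C)C)C(C)C)C(O)c1ccc(O[Si](C)(C)C(C)(C)C)c(OC)c1 | intermediate
19 | (3R)-3-{[(tert-butyldimethylsilyl)oxy]methyl}-4-{2-[hydroxy(4-hydroxy-3-methoxyphenyl)methyl]-5-methoxy-4-(triisopropylsilyloxy)phenyl}butanal (key-step precursor) | COc1cc(C[C@@H](CO[Si](C)(C)C(C)(C)C)CC=O)c(cc1O[Si](C(C)C)(C(C)C)C(C)C)C(O)c1ccc(O)c(OC)c1 | intermediate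
20 | E-enamine of 19 with the (R)-catalyst, carrying the para-quinone methide at C1 (formed in the flask) | COc1cc(C[C@@H](CO[Si](C)(C)C(C)(C)C)/C=C/N2CCC[C@@H]2C(O[Si](C)(C)C)(c2ccccc2)c2ccccc2)c(cc1O[Si](C(C)C)(C(C)C)C(C)C)C=C1C=CC(=O)C(OC)=C1 | intermediate
21 | (1S,2R,3R)-3-{[(tert-butyldimethylsilyl)oxy]methyl}-1-(4-hydroxy-3-methoxyphenyl)-6-methoxy-7-(triisopropylsilyloxy)-1,2,3,4-tetrahydronaphthalene-2-carbaldehyde (key-step product) | COc1cc([C@H]2c3cc(O[Si](C(C)C)(C(C)C)C(C)C)c(OC)cc3C[C@@H](CO[Si](C)(C)C(C)(C)C)[C@@H]2C=O)ccc1O | intermediate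
22 | (1S,2R,3R)-3-{[(tert-butyldimethylsilyl)oxy]methyl}-1-[4-(tert-butyldimethylsilyloxy)-3-methoxyphenyl]-6-methoxy-7-(triisopropylsilyloxy)-1,2,3,4-tetrahydronaphthalene-2-carbaldehyde | COc1cc([C@H]2c3cc(O[Si](C(C)C)(C(C)C)C(C)C)c(OC)cc3C[C@@H](CO[Si](C)(C)C(C)(C)C)[C@@H]2C=O)ccc1O[Si](C)(C)C(C)(C)C | intermediate
23 | [(1S,2R,3R)-3-{[(tert-butyldimethylsilyl)oxy]methyl}-1-[4-(tert-butyldimethylsilyloxy)-3-methoxyphenyl]-6-methoxy-7-(triisopropylsilyloxy)-1,2,3,4-tetrahydronaphthalen-2-yl]methanol | COc1cc([C@H]2c3cc(O[Si](C(C)C)(C(C)C)C(C)C)c(OC)cc3C[C@@H](CO[Si](C)(C)C(C)(C)C)[C@@H]2CO)ccc1O[Si](C)(C)C(C)(C)C | intermediate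
24 | p-coumaric acid | O=C(O)/C=C/c1ccc(O)cc1 | starting material
25 | tert-butyldimethylsilyl (E)-3-[4-(tert-butyldimethylsilyloxy)phenyl]prop-2-enoate (formed in the flask) | CC(C)(C)[Si](C)(C)OC(=O)/C=C/c1ccc(O[Si](C)(C)C(C)(C)C)cc1 | intermediate
26 | (E)-3-[4-(tert-butyldimethylsilyloxy)phenyl]prop-2-enoic acid | O=C(O)/C=C/c1ccc(O[Si](C)(C)C(C)(C)C)cc1 | intermediate
27 | [(1S,2R,3R)-3-{[(tert-butyldimethylsilyl)oxy]methyl}-1-[4-(tert-butyldimethylsilyloxy)-3-methoxyphenyl]-6-methoxy-7-(triisopropylsilyloxy)-1,2,3,4-tetrahydronaphthalen-2-yl]methyl (E)-3-[4-(tert-butyldimethylsilyloxy)phenyl]prop-2-enoate | COc1cc([C@H]2c3cc(O[Si](C(C)C)(C(C)C)C(C)C)c(OC)cc3C[C@@H](CO[Si](C)(C)C(C)(C)C)[C@@H]2COC(=O)/C=C/c2ccc(O[Si](C)(C)C(C)(C)C)cc2)ccc1O[Si](C)(C)C(C)(C)C | intermediate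
28 | [(1S,2R,3R)-7-hydroxy-1-(4-hydroxy-3-methoxyphenyl)-3-(hydroxymethyl)-6-methoxy-1,2,3,4-tetrahydronaphthalen-2-yl]methyl (E)-3-(4-hydroxyphenyl)prop-2-enoate | COc1cc([C@H]2c3cc(O)c(OC)cc3C[C@@H](CO)[C@@H]2COC(=O)/C=C/c2ccc(O)cc2)ccc1O | target

**Step count**

Total: 17 steps. Longest linear sequence: 14 steps (1 → 28 through steps 1, 2, 3, 5, 6, 7, 9, 10, 11, 12, 13, 14, 16, 17); steps 4, 8 and 15 are side branches.

**Steps most likely to fail**

1. Step 12 (ring B closure). The dehydration to the quinone methide may be slow under the buffered amine/acid conditions, the quinone methide may be intercepted by the amine or by a phenol of a second molecule (oligomerisation), or the C3 centre may transmit its configuration to C1 poorly. The fallback sets out from 18 and returns at 22. Aldehyde 18 would be treated with t-BuMe2SiOTf and Et3N in CH2Cl2 (−78 → 0 °C), which converts the aldehyde into its silyl enol ether and silylates the carbinol to give the bis-silylated enol ether F1. Catalytic Me3SiOTf in CH2Cl2 at −78 °C would then ionise the benzhydryl silyl ether to the diarylmethyl cation, stabilised by the para-oxygens of both rings, and the silyl enol ether would capture it in an intramolecular Mukaiyama-type alkylation (the same C1–C2 bond, the same chair preference, sharpened by the low temperature). Aqueous work-up should give 22 directly, so that steps 11 and 13 are also bypassed.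

2. Step 11 (release of the pendant phenol). The ring A triisopropylsilyl ether may be lost along with the tert-butyldimethylsilyl ether if discrimination is insufficient, and the aldehyde may undergo base-induced aldol condensation during the methanolysis. The fallback sets out from 12 and returns at 19 and uses a far more labile silyl group on the pendant ring. Vanillin 13 would be silylated with Et3SiCl and imidazole to 3-methoxy-4-(triethylsilyloxy)benzaldehyde F2. The aryllithium 15 from 12 would be added to it at −78 °C, with an acetic acid quench at that temperature, to give the triethylsilyl benzhydrol F3. Buffered OsO4/NaIO4/2,6-lutidine cleavage would pass through the diol F4 to the triethylsilyl aldehyde F5. A few minutes with catalytic K2CO3 in MeOH at −20 °C should then remove only the aryl triethylsilyl ether and give 19.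

3. Step 17 (global desilylation). During the long fluoride exposure that the primary alkyl silyl ether requires, the coumaroyl group may migrate from the C2a oxygen to the freed C3a hydroxyl or be cleaved, and cleavage of the aryl triisopropylsilyl ether may be incomplete under milder conditions. The fallback sets out from 27 and returns at 28 through a staged, orthogonal deprotection. Brief treatment with Bu4NF/AcOH in THF at −20 → 0 °C should remove only the three aryl silyl groups and give the triphenol F6, in which the C3a oxygen is still silylated so that no neighbouring hydroxyl can accept the acyl group. The remaining alkyl silyl ether would then be cleaved under acidic conditions (HF·pyridine in THF/pyridine, 0 °C → rt), where acyl migration is slow, to give 28.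

**Further compounds**

F1 | step 12 | tert-butyldimethylsilyl enol ether of 18 with the carbinol also silylated (enol ether geometry not defined) | COc1cc(C[C@@H](CO[Si](C)(C)C(C)(C)C)C=CO[Si](C)(C)C(C)(C)C)c(cc1O[Si](C(C)C)(C(C)C)C(C)C)C(O[Si](C)(C)C(C)(C)C)c1ccc(O[Si](C)(C)C(C)(C)C)c(OC)c1
F2 | step 11 | 3-methoxy-4-(triethylsilyloxy)benzaldehyde | COc1cc(C=O)ccc1O[Si](CC)(CC)CC
F3 | step 11 | {2-[(2S)-2-{[(tert-butyldimethylsilyl)oxy]methyl}pent-4-en-1-yl]-4-methoxy-5-(triisopropylsilyloxy)phenyl}[3-methoxy-4-(triethylsilyloxy)phenyl]methanol | C=CC[C@@H](Cc1cc(OC)c(O[Si](C(C)C)(C(C)C)C(C)C)cc1C(O)c1ccc(O[Si](CC)(CC)CC)c(OC)c1)CO[Si](C)(C)C(C)(C)C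
F4 | step 11 | (4R)-4-{[(tert-butyldimethylsilyl)oxy]methyl}-5-{2-[hydroxy[3-methoxy-4-(triethylsilyloxy)phenyl]methyl]-5-methoxy-4-(triisopropylsilyloxy)phenyl}pentane-1,2-diol (formed in the flask) | COc1cc(C[C@@H](CO[Si](C)(C)C(C)(C)C)CC(O)CO)c(cc1O[Si](C(C)C)(C(C)C)C(C)C)C(O)c1ccc(O[Si](CC)(CC)CC)c(OC)c1
F5 | step 11 | (3R)-3-{[(tert-butyldimethylsilyl)oxy]methyl}-4-{2-[hydroxy[3-methoxy-4-(triethylsilyloxy)phenyl]methyl]-5-methoxy-4-(triisopropylsilyloxy)phenyl}butanal | COc1cc(C[C@@H](CO[Si](C)(C)C(C)(C)C)CC=O)c(cc1O[Si](C(C)C)(C(C)C)C(C)C)C(O)c1ccc(O[Si](CC)(CC)CC)c(OC)c1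
F6 | step 17 | [(1S,2R,3R)-3-{[(tert-butyldimethylsilyl)oxy]methyl}-7-hydroxy-1-(4-hydroxy-3-methoxyphenyl)-6-methoxy-1,2,3,4-tetrahydronaphthalen-2-yl]methyl (E)-3-(4-hydroxyphenyl)prop-2-enoate | COc1cc([C@H]2c3cc(O)c(OC)cc3C[C@@H](CO[Si](C)(C)C(C)(C)C)[C@@H]2COC(=O)/C=C/c2ccc(O)cc2)ccc1O
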